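**Retrosynthetic overview**

1. 12 ⇒ 10 + 11: the last bond is C-prenylation of the tri-acyl carbon by zerovalent-palladium allylation, which sets the last quaternary centre.
2. 10 ⇒ 8: key step. The acetyl C=O is made by C=C → C=O cleavage of an isopropenyl group (carbon–oxygen bond formation). Carrying the acetyl as isopropenyl lets both side chains of the cascade precursor be the same prenyl group.
3. 8 ⇒ 7: one oxidative radical cascade closes the bicyclo[3.2.1]octane first (5-exo), then the fused cyclopentane (5-exo).
4. 7 ⇒ 6: enantioselective dearomatising C-methylation of a symmetric arene (new step) sets the quaternary stereocentre that steers all later ones.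
5. 6 ⇒ phloroglucinol 1, isobutyryl chloride 2 and prenyl bromide 4 by two aromatic substitutions.

Assumption: enolised β-triketones (7, 8, 10 and related compounds) are written as one tautomer, and the CIP descriptors refer to the tautomer drawn.

**Route**

Step 1
Reactants: 1 phloroglucinol (benzene-1,3,5-triol); 2 isobutyryl chloride (2-methylpropanoyl chloride)
Product: 3 phlorisobutyrophenone [2-methyl-1-(2,4,6-trihydroxyphenyl)propan-1-one]
Conditions: AlCl3 (3.5 equiv), PhNO2, 65 °C; ice/aq. HCl work-up
Reagents that add atoms: none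
Why: Friedel–Crafts acylation of the very electron-rich arene stops at mono-acylation because the AlCl3-chelated aryl ketone is deactivated; no stereocentre is formed.

Step 2
Reactants: 3 phlorisobutyrophenone; 4 prenyl bromide (1-bromo-3-methylbut-2-ene, 2.1 equiv)
Product: 6 deoxycohumulone [2-methyl-1-[2,4,6-trihydroxy-3,5-bis(3-methylbut-2-en-1-yl)phenyl]propan-1-one], via 3-prenylphlorisobutyrophenone 5 (not isolated)
Conditions: 10% aq. KOH, 0 °C
Reagents that add atoms: none
Why: C-alkylation of the phloroglucinolate in water (hydrogen bonding suppresses O-alkylation) occurs at the two free ring carbons by SN2 attack on the primary allylic bromide; stoichiometry and low temperature limit the dearomatising third prenylation.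

Step 3
Reactants: 6 deoxycohumulone
Product: 7 (6S)-3,5-dihydroxy-6-methyl-4,6-bis(3-methylbut-2-en-1-yl)-2-(2-methylpropanoyl)cyclohexa-2,4-dien-1-one
Conditions: MeI (1.05 equiv), N-(9-anthracenylmethyl)cinchonidinium or -cinchoninium chloride (10 mol %, whichever gives the drawn configuration), CsOH·H2O (2.2 equiv), toluene/CH2Cl2 4:1, −40 °C
Reagents that add atoms: iodomethane (MeI), CI
Why: Proposed new method: asymmetric phase-transfer C-methylation that dearomatises the symmetric arene 6; solid CsOH gives the 4-phenoxide, which enters the organic phase as a contact ion pair with the chiral ammonium (N+ over one ring face, 9-OH hydrogen-bonded to the phenoxide oxygen, anthracenyl wall over one of the two enantiotopic prenyl-bearing ortho carbons), so MeI alkylates the exposed ortho carbon from the open face and creates the (S) quaternary centre, C- over O-methylation following from the tight ion pair in a non-polar medium and over-methylation being curbed because the more acidic product is parked as its poorly nucleophilic triketonate; the closest known reactions are cinchona-ammonium phase-transfer methylation of indanone enolates and phase-transfer alkylative dearomatisation of acylphloroglucinols with activated electrophiles, and which of the two pseudoenantiomeric salts delivers the (S) product is fixed in a first screen.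

Step 4
Reactants: 7 (6S)-methylated dearomatised triketone
Product: 8 (1S,3R,5R,7S)-10-hydroxy-4,4,7-trimethyl-9-(2-methylpropanoyl)-3-(prop-1-en-2-yl)tricyclo[5.3.1.0^{1,5}]undec-9-ene-8,11-dione (CMe2 carbon on the side of the one-carbon ketone bridge, isopropenyl cis to the ring-fusion H)
Conditions: Mn(OAc)3·2H2O (2.2 equiv), Cu(OAc)2·H2O (20 mol %), degassed AcOH, 23 °C; chromatography
Reagents that add atoms: none
Why: Mn(OAc)3/Cu(OAc)2 oxidative free-radical cyclisation: the trivalent manganese enolate gives the radical at the prenyl-bearing enol carbon, which adds 5-exo to the prenyl group on the quaternary carbon (that centre fixes both bridgeheads), the tertiary radical then adds 5-exo to the second prenyl group with the new side chain on the convex face (cis to the ring-fusion H), and divalent copper oxidises the last radical to the isopropenyl group; the first closure has little exo/endo bias, so 8 is separated from its ring-fusion diastereomer, expected in comparable amount.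

Step 5
Reactants: 8 tricyclic isopropenyl enol-dione
Product: 10 (1S,3S,5R,7S)-3-acetyl-10-hydroxy-4,4,7-trimethyl-9-(2-methylpropanoyl)tricyclo[5.3.1.0^{1,5}]undec-9-ene-8,11-dione, via secondary ozonide 9 (not isolated)
Conditions: O3, CH2Cl2, −78 °C (Sudan Red 7B end point); then Me2S, −78 → 23 °C
Reagents that add atoms: ozone, [O-][O+]=O
Why: Ozonolysis (Criegee mechanism) of the only electron-rich C=C, the 1,1-disubstituted isopropenyl group, forms the acetyl carbon–oxygen bond and excises CH2, while the chelated, acyl-substituted enol is electron-poor and is spared at −78 °C with indicator control; no stereocentre is touched and the α-carbon is not enolised under these neutral conditions.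

Step 6
Reactants: 10 tricyclic methyl ketone; 11 prenyl acetate (3-methylbut-2-en-1-yl acetate, 1.5 equiv)
Product: 12 (1R,3S,5R,7S,9S)-3-acetyl-4,4,7-trimethyl-9-(3-methylbut-2-en-1-yl)-9-(2-methylpropanoyl)tricyclo[5.3.1.0^{1,5}]undecane-8,10,11-trione (target)
Conditions: Pd(PPh3)4 (5 mol %), Et3N (1.2 equiv), THF, 40 °C
Reagents that add atoms: none
Why: Tsuji–Trost allylation: zerovalent palladium ionises 11 to the π-prenyl complex, which the soft triethylammonium triketonate of 10 attacks through carbon at the CH2 terminus (O-prenyl by-products are re-ionised and funnelled to the C-product); the planar enolate is attacked on the face syn to the one-carbon ketone bridge, away from the two-carbon bridge and its endo hydrogens, so prenyl ends syn to that bridge and isobutyryl toward the two-carbon bridge (9S).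

**Compound list**

1 | phloroglucinol (benzene-1,3,5-triol) | Oc1cc(O)cc(O)c1 | starting material
2 | isobutyryl chloride (2-methylpropanoyl chloride) | CC(C)C(Cl)=O | starting material
3 | phlorisobutyrophenone, 2-methyl-1-(2,4,6-trihydroxyphenyl)propan-1-one | CC(C)C(=O)c1c(O)cc(O)cc1O | intermediate
4 | prenyl bromide (1-bromo-3-methylbut-2-ene) | CC(C)=CCBr | starting material
5 | 3-prenylphlorisobutyrophenone, 2-methyl-1-[2,4,6-trihydroxy-3-(3-methylbut-2-en-1-yl)phenyl]propan-1-one (not isolated) | CC(C)C(=O)c1c(O)cc(O)c(CC=C(C)C)c1O | intermediate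
6 | deoxycohumulone, 2-methyl-1-[2,4,6-trihydroxy-3,5-bis(3-methylbut-2-en-1-yl)phenyl]propan-1-one | CC(C)C(=O)c1c(O)c(CC=C(C)C)c(O)c(CC=C(C)C)c1O | intermediate
7 | (6S)-3,5-dihydroxy-6-methyl-4,6-bis(3-methylbut-2-en-1-yl)-2-(2-methylpropanoyl)cyclohexa-2,4-dien-1-one | CC(C)C(=O)C1=C(O)C(CC=C(C)C)=C(O)[C@](C)(CC=C(C)C)C1=O | intermediate
8 | (1S,3R,5R,7S)-10-hydroxy-4,4,7-trimethyl-9-(2-methylpropanoyl)-3-(prop-1-en-2-yl)tricyclo[5.3.1.0^{1,5}]undec-9-ene-8,11-dione | CC(=C)[C@H]1C[C@]23C(=O)[C@](C)(C[C@@H]2C1(C)C)C(=O)C(C(=O)C(C)C)=C3O | intermediate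
9 | secondary ozonide of 8: the isopropenyl group converted into a 3-methyl-1,2,4-trioxolan-3-yl group, ring stereocentres as in 8, mixture at the trioxolane carbon (not isolated) | CC4(OCOO4)[C@H]1C[C@]23C(=O)[C@](C)(C[C@@H]2C1(C)C)C(=O)C(C(=O)C(C)C)=C3O | intermediate
10 | (1S,3S,5R,7S)-3-acetyl-10-hydroxy-4,4,7-trimethyl-9-(2-methylpropanoyl)tricyclo[5.3.1.0^{1,5}]undec-9-ene-8,11-dione | CC(=O)[C@H]1C[C@]23C(=O)[C@](C)(C[C@@H]2C1(C)C)C(=O)C(C(=O)C(C)C)=C3O | intermediate
11 | prenyl acetate (3-methylbut-2-en-1-yl acetate) | CC(C)=CCOC(C)=O | starting material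
12 | (1R,3S,5R,7S,9S)-3-acetyl-4,4,7-trimethyl-9-(3-methylbut-2-en-1-yl)-9-(2-methylpropanoyl)tricyclo[5.3.1.0^{1,5}]undecane-8,10,11-trione | CC(=O)[C@H]1C[C@]23C(=O)[C@](C)(C[C@@H]2C1(C)C)C(=O)[C@](CC=C(C)C)(C(=O)C(C)C)C3=O | target

**Step count and risks**

Total steps: 6. Longest linear sequence: 6 steps (fully linear from 1).

Steps most likely to fail:

Step 3 (the proposed new step; the level of enantiocontrol is unknown). Fallback with known chemistry: from 6, methylate without chiral control (NaOMe, MeI, MeOH, 0 → 23 °C, the standard dearomatising C-alkylation of acylphloroglucinols) to give racemic 3,5-dihydroxy-6-methyl-4,6-bis(3-methylbut-2-en-1-yl)-2-(2-methylpropanoyl)cyclohexa-2,4-dien-1-one F1. Resolve it by preparative chiral supercritical-fluid chromatography (amylose tris(3,5-dimethylphenylcarbamate) phase, CO2/MeOH). The (6S) fraction is 7, where the route is rejoined.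

Step 4 (moderate yield, and about half of the material is lost as the ring-fusion diastereomer). Fallback by halogen-atom transfer instead of enol oxidation: from 7, NBS (1.0 equiv, CH2Cl2, −78 °C) brominates the prenyl-bearing enol carbon to give 4-bromo-3-hydroxy-6-methyl-4,6-bis(3-methylbut-2-en-1-yl)-2-(2-methylpropanoyl)cyclohex-2-ene-1,5-dione F2 (quaternary methyl centre unchanged, mixture at C–Br). Et3B (0.3 equiv)/air in benzene at 23 °C then starts a bromine-atom-transfer double 5-exo cyclisation to the tertiary bromide 3-(2-bromopropan-2-yl)-10-hydroxy-4,4,7-trimethyl-9-(2-methylpropanoyl)tricyclo[5.3.1.0^{1,5}]undec-9-ene-8,11-dione F3 (ring stereocentres as in 8). KOtBu (2.2 equiv, THF, 0 °C) eliminates HBr toward a methyl group, and the route is rejoined at 8.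

Step 6 (C- versus O-alkylation at a tri-acyl carbon, and facial selectivity). Fallback by O-alkylation and sigmatropic shift: from 10, 3-chloro-3-methylbut-1-yne with CuCl2 (1 mol %) and DBU in MeCN at 0 °C gives the propargyl enol ether 3-acetyl-4,4,7-trimethyl-10-[(2-methylbut-3-yn-2-yl)oxy]-9-(2-methylpropanoyl)tricyclo[5.3.1.0^{1,5}]undec-9-ene-8,11-dione F4. Semi-hydrogenation (H2, Pd on CaCO3 poisoned with Pb(OAc)2, quinoline, EtOAc) gives the allyl enol ether 3-acetyl-4,4,7-trimethyl-10-[(2-methylbut-3-en-2-yl)oxy]-9-(2-methylpropanoyl)tricyclo[5.3.1.0^{1,5}]undec-9-ene-8,11-dione F5. Heating in toluene at 80 °C effects a [3,3] Claisen shift that delivers the prenyl group to the acyl-bearing carbon from the same less hindered face, arriving at 12.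

**Further compounds**

F1 | step 3 | racemic 3,5-dihydroxy-6-methyl-4,6-bis(3-methylbut-2-en-1-yl)-2-(2-methylpropanoyl)cyclohexa-2,4-dien-1-one | CC(C)C(=O)C1=C(O)C(CC=C(C)C)=C(O)C(C)(CC=C(C)C)C1=O
F2 | step 4 | 4-bromo-3-hydroxy-6-methyl-4,6-bis(3-methylbut-2-en-1-yl)-2-(2-methylpropanoyl)cyclohex-2-ene-1,5-dione (methyl-bearing centre as in 7) | CC(C)C(=O)C1=C(O)C(Br)(CC=C(C)C)C(=O)[C@](C)(CC=C(C)C)C1=O
F3 | step 4 | 3-(2-bromopropan-2-yl)-10-hydroxy-4,4,7-trimethyl-9-(2-methylpropanoyl)tricyclo[5.3.1.0^{1,5}]undec-9-ene-8,11-dione (ring stereocentres as in 8) | CC(C)(Br)[C@H]1C[C@]23C(=O)[C@](C)(C[C@@H]2C1(C)C)C(=O)C(C(=O)C(C)C)=C3O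
F4 | step 6 | 3-acetyl-4,4,7-trimethyl-10-[(2-methylbut-3-yn-2-yl)oxy]-9-(2-methylpropanoyl)tricyclo[5.3.1.0^{1,5}]undec-9-ene-8,11-dione (stereocentres as in 10) | CC(=O)[C@H]1C[C@]23C(=O)[C@](C)(C[C@@H]2C1(C)C)C(=O)C(C(=O)C(C)C)=C3OC(C)(C)C#C
F5 | step 6 | 3-acetyl-4,4,7-trimethyl-10-[(2-methylbut-3-en-2-yl)oxy]-9-(2-methylpropanoyl)tricyclo[5.3.1.0^{1,5}]undec-9-ene-8,11-dione (stereocentres as in 10) | CC(=O)[C@H]1C[C@]23C(=O)[C@](C)(C[C@@H]2C1(C)C)C(=O)C(C(=O)C(C)C)=C3OC(C)(C)C=C
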